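**Retrosynthetic overview**
- The C12 acetate is put on last. The C7=C8 alkene comes from dehydration of a β-hydroxy ketone.
- Key disconnection C7–C8: intermolecular aldol between the lithium dienolate of an (R)-4-silyloxy-4-octadienylcyclopentenone and methyl (4R,5Z)-4-acetoxy-7-oxohept-5-enoate.
- Ring fragment: (S)-4-silyloxycyclopentenone; anti-selective 1,2-propargylation sets C12; copper-mediated alkyne coupling and semi-hydrogenation give the (Z,Z)-chain; desilylation and oxidation move the carbonyl.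
- Enal fragment: acyl Sonogashira ynone; asymmetric transfer hydrogenation sets C4; Lindlar reduction sets 5Z; oxidation gives the aldehyde.
- Ring order: no ring is formed. The single cyclopentenone ring is bought and carried through.

Assumption: (S)-4-[(tert-butyldimethylsilyl)oxy]cyclopent-2-en-1-one is taken as a catalogue starting material (both enantiomers are sold); C1–C20 below are the target's carbon numbers (ester carbon C1, ring C8–C12).

**Step 1**
Reactants: 1 (S)-4-[(tert-butyldimethylsilyl)oxy]cyclopent-2-en-1-one; 2 propargyl bromide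
Product: 4 (1R,4S)-4-[(tert-butyldimethylsilyl)oxy]-1-(prop-2-yn-1-yl)cyclopent-2-en-1-ol (OH cis to OTBS), via allenylzinc bromide 3 (not isolated)
Conditions: Zn dust (activated), THF, 0 °C → rt; aq. NH4Cl work-up; chromatography
Reagents that add atoms: none
Why: Barbier-type zinc carbonyl propargylation: the allenylzinc adds 1,2 (SE2') to give the homopropargylic tertiary alcohol, attacking anti to the C4 silyloxy group, which sets the future C12; the minor diastereomer and any allenyl isomer are removed by chromatography.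

**Step 2**
Reactants: 4 (1R,4S)-4-[(tert-butyldimethylsilyl)oxy]-1-(prop-2-yn-1-yl)cyclopent-2-en-1-ol; 5 1-bromopent-2-yne
Product: 6 (1R,4S)-4-[(tert-butyldimethylsilyl)oxy]-1-(octa-2,5-diyn-1-yl)cyclopent-2-en-1-ol
Conditions: CuI, n-Bu4NCl, K2CO3, DMF, rt, N2
Reagents that add atoms: none
Why: Copper-mediated sp–sp3 coupling (Jeffery conditions): the copper acetylide displaces the primary propargylic bromide (SN2) to give the skipped diyne; CuI and n-Bu4NCl are promoters, and the free OH and silyl ether are tolerated.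

**Step 3**
Reactants: 6 (1R,4S)-4-[(tert-butyldimethylsilyl)oxy]-1-(octa-2,5-diyn-1-yl)cyclopent-2-en-1-ol
Product: 7 (1R,4S)-4-[(tert-butyldimethylsilyl)oxy]-1-[(2Z,5Z)-octa-2,5-dien-1-yl]cyclopent-2-en-1-ol
Conditions: H2 (1 atm), Ni(OAc)2·4H2O/NaBH4 (nickel boride, 20 mol %), H2NCH2CH2NH2, EtOH, rt; stop after 2 equiv H2
Reagents that add atoms: none
Why: Brown nickel boride semi-hydrogenation adds H2 syn to both alkynes, giving the (14Z,17Z) skipped diene; the amine-poisoned catalyst leaves the hindered ring alkene alone.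

**Step 4**
Reactants: 7 (1R,4S)-4-[(tert-butyldimethylsilyl)oxy]-1-[(2Z,5Z)-octa-2,5-dien-1-yl]cyclopent-2-en-1-ol
Product: 8 (1R,4S)-1-[(2Z,5Z)-octa-2,5-dien-1-yl]cyclopent-2-ene-1,4-diol
Conditions: n-Bu4NF, THF, 0 °C → rt
Reagents that add atoms: none
Why: Fluoride desilylation driven by Si–F bond formation; the non-acidic medium spares the tertiary allylic alcohol and the skipped diene.

**Step 5**
Reactants: 8 (1R,4S)-1-[(2Z,5Z)-octa-2,5-dien-1-yl]cyclopent-2-ene-1,4-diol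
Product: 9 (R)-4-hydroxy-4-[(2Z,5Z)-octa-2,5-dien-1-yl]cyclopent-2-en-1-one
Conditions: MnO2 (activated, excess), CH2Cl2, rt
Reagents that add atoms: none
Why: Allylic oxidation: MnO2 oxidizes only the secondary allylic alcohol, so the carbonyl now sits at the former silyloxy carbon and the untouched tertiary carbinol becomes the quaternary C12.

**Step 6**
Reactants: 9 (R)-4-hydroxy-4-[(2Z,5Z)-octa-2,5-dien-1-yl]cyclopent-2-en-1-one
Product: 10 (R)-4-[(2Z,5Z)-octa-2,5-dien-1-yl]-4-[(trimethylsilyl)oxy]cyclopent-2-en-1-one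
Conditions: Me3SiCl, imidazole, DMF, 0 °C → rt
Reagents that add atoms: chlorotrimethylsilane C[Si](C)(C)Cl
Why: Imidazole-promoted O-silylation masks the tertiary OH for the enolate step without enolizing the ketone.

**Step 7**
Reactants: 11 methyl 4-chloro-4-oxobutanoate; 12 tert-butyldimethyl(prop-2-yn-1-yloxy)silane
Product: 13 methyl 7-[(tert-butyldimethylsilyl)oxy]-4-oxohept-5-ynoate
Conditions: PdCl2(PPh3)2 (2 mol %), CuI (4 mol %), Et3N, THF, rt
Reagents that add atoms: none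
Why: Acyl Sonogashira coupling: oxidative addition of the acid chloride to palladium, transmetalation from the copper acetylide and reductive elimination give the ynone with the ester intact.

**Step 8**
Reactants: 13 methyl 7-[(tert-butyldimethylsilyl)oxy]-4-oxohept-5-ynoate
Product: 14 methyl (R)-7-[(tert-butyldimethylsilyl)oxy]-4-hydroxyhept-5-ynoate
Conditions: Ru[(R,R)-TsNCHPhCHPhNH](p-cymene) (1 mol %), i-PrOH, rt; crude used at once
Reagents that add atoms: none
Why: Noyori asymmetric transfer hydrogenation of an alkynyl ketone: bifunctional hydride/proton transfer from the (R,R)-complex gives the (R)-propargylic alcohol, which sets C4; the neutral medium avoids lactonization.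

**Step 9**
Reactants: 14 methyl (R)-7-[(tert-butyldimethylsilyl)oxy]-4-hydroxyhept-5-ynoate
Product: 15 methyl (R)-4-acetoxy-7-[(tert-butyldimethylsilyl)oxy]hept-5-ynoate
Conditions: Ac2O, pyridine, DMAP (cat.), CH2Cl2, 0 °C → rt
Reagents that add atoms: acetic anhydride CC(=O)OC(C)=O
Why: DMAP-catalysed acylation installs the C4 acetate with retention and caps the γ-hydroxy ester before it can close to the lactone.

**Step 10**
Reactants: 15 methyl (R)-4-acetoxy-7-[(tert-butyldimethylsilyl)oxy]hept-5-ynoate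
Product: 16 methyl (R)-4-acetoxy-7-hydroxyhept-5-ynoate
Conditions: HF·pyridine, pyridine, THF, 0 °C → rt
Reagents that add atoms: none
Why: Buffered HF cleaves the primary silyl ether; the linear alkyne prevents acetyl migration, and the ester and acetate survive.

**Step 11**
Reactants: 16 methyl (R)-4-acetoxy-7-hydroxyhept-5-ynoate
Product: 17 methyl (4R,5Z)-4-acetoxy-7-hydroxyhept-5-enoate
Conditions: H2 (1 atm), Pd/CaCO3 poisoned with Pb(OAc)2, quinoline, EtOAc, rt
Reagents that add atoms: none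
Why: Lindlar semi-hydrogenation adds H2 syn on the poisoned palladium surface, which sets the 5Z alkene.

**Step 12**
Reactants: 17 methyl (4R,5Z)-4-acetoxy-7-hydroxyhept-5-enoate
Product: 18 methyl (4R,5Z)-4-acetoxy-7-oxohept-5-enoate
Conditions: Dess–Martin periodinane, pyridine, CH2Cl2, 0 °C; short filtration, used at once, dim light
Reagents that add atoms: none
Why: Buffered Dess–Martin oxidation gives the Z-enal without over-oxidation and, at 0 °C, without Z→E isomerization.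

**Step 13**
Reactants: 10 (R)-4-[(2Z,5Z)-octa-2,5-dien-1-yl]-4-[(trimethylsilyl)oxy]cyclopent-2-en-1-one; 18 methyl (4R,5Z)-4-acetoxy-7-oxohept-5-enoate
Product: 20 methyl (4R,5Z)-4-acetoxy-7-hydroxy-7-[(2S)-2-[(2Z,5Z)-octa-2,5-dien-1-yl]-5-oxo-2-[(trimethylsilyl)oxy]cyclopent-3-en-1-yl]hept-5-enoate (C7/C8 epimer mixture), via lithium dienolate 19 (not isolated)
Conditions: LiN(i-Pr)2, THF, −78 °C, 30 min; then 18, −78 °C, 15 min; AcOH quench at −78 °C
Reagents that add atoms: none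
Why: Intermolecular aldol addition: the kinetic lithium enolate at the only enolizable carbon adds 1,2 to the aldehyde at −78 °C and forms C7–C8; the new C7 and C8 centres are erased in step 14, and C4, C12 and 5Z are untouched.

**Step 14**
Reactants: 20 methyl (4R,5Z)-4-acetoxy-7-hydroxy-7-[(2S)-2-[(2Z,5Z)-octa-2,5-dien-1-yl]-5-oxo-2-[(trimethylsilyl)oxy]cyclopent-3-en-1-yl]hept-5-enoate
Product: 22 methyl (4R,5Z,7E)-4-acetoxy-7-[(2S)-2-[(2Z,5Z)-octa-2,5-dien-1-yl]-5-oxo-2-[(trimethylsilyl)oxy]cyclopent-3-en-1-ylidene]hept-5-enoate, via C7 mesylate 21 (not isolated)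
Conditions: MsCl, Et3N, CH2Cl2, −20 °C → rt, dark; chromatography
Reagents that add atoms: none
Why: Mesylation followed by E1cB elimination through the ketone enolate gives the cross-conjugated alkylidene cyclopentenone, expected mainly as 7E (C6 anti to the C9 carbonyl); the methanesulfonyl group leaves again, and the minor 7Z isomer is separated.

**Step 15**
Reactants: 22 methyl (4R,5Z,7E)-4-acetoxy-7-[(2S)-2-[(2Z,5Z)-octa-2,5-dien-1-yl]-5-oxo-2-[(trimethylsilyl)oxy]cyclopent-3-en-1-ylidene]hept-5-enoate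
Product: 23 methyl (4R,5Z,7E)-4-acetoxy-7-[(2S)-2-hydroxy-2-[(2Z,5Z)-octa-2,5-dien-1-yl]-5-oxocyclopent-3-en-1-ylidene]hept-5-enoate
Conditions: AcOH–THF–H2O (3:1:1), rt, dark
Reagents that add atoms: none
Why: Mild acid hydrolysis of the tertiary trimethylsilyl ether; the C12–O bond is not ionized (the flanking alkenes are electron-poor), and the esters and polyene survive.

**Step 16**
Reactants: 23 methyl (4R,5Z,7E)-4-acetoxy-7-[(2S)-2-hydroxy-2-[(2Z,5Z)-octa-2,5-dien-1-yl]-5-oxocyclopent-3-en-1-ylidene]hept-5-enoate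
Product: 24 methyl (4R,5Z,7E)-4-acetoxy-7-[(2S)-2-acetoxy-2-[(2Z,5Z)-octa-2,5-dien-1-yl]-5-oxocyclopent-3-en-1-ylidene]hept-5-enoate
Conditions: Ac2O, DMAP, Et3N, CH2Cl2, rt, dark
Reagents that add atoms: acetic anhydride CC(=O)OC(C)=O
Why: DMAP-catalysed acyl transfer acetylates the hindered tertiary alcohol on oxygen with retention at C12, giving the target.

**Compound list**
1 | (S)-4-[(tert-butyldimethylsilyl)oxy]cyclopent-2-en-1-one | O=C1C=C[C@@H](O[Si](C)(C)C(C)(C)C)C1 | starting material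
2 | propargyl bromide (3-bromoprop-1-yne) | C#CCBr | starting material
3 | allenylzinc bromide | C=C=C[Zn]Br | intermediate
4 | (1R,4S)-4-[(tert-butyldimethylsilyl)oxy]-1-(prop-2-yn-1-yl)cyclopent-2-en-1-ol | C#CC[C@]1(O)C=C[C@@H](O[Si](C)(C)C(C)(C)C)C1 | intermediate
5 | 1-bromopent-2-yne | CCC#CCBr | starting material
6 | (1R,4S)-4-[(tert-butyldimethylsilyl)oxy]-1-(octa-2,5-diyn-1-yl)cyclopent-2-en-1-ol | CCC#CCC#CC[C@]1(O)C=C[C@@H](O[Si](C)(C)C(C)(C)C)C1 | intermediate
7 | (1R,4S)-4-[(tert-butyldimethylsilyl)oxy]-1-[(2Z,5Z)-octa-2,5-dien-1-yl]cyclopent-2-en-1-ol | CC/C=C\C/C=C\C[C@]1(O)C=C[C@@H](O[Si](C)(C)C(C)(C)C)C1 | intermediate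
8 | (1R,4S)-1-[(2Z,5Z)-octa-2,5-dien-1-yl]cyclopent-2-ene-1,4-diol | CC/C=C\C/C=C\C[C@]1(O)C=C[C@@H](O)C1 | intermediate
9 | (R)-4-hydroxy-4-[(2Z,5Z)-octa-2,5-dien-1-yl]cyclopent-2-en-1-one | CC/C=C\C/C=C\C[C@]1(O)C=CC(=O)C1 | intermediate
10 | (R)-4-[(2Z,5Z)-octa-2,5-dien-1-yl]-4-[(trimethylsilyl)oxy]cyclopent-2-en-1-one | CC/C=C\C/C=C\C[C@]1(O[Si](C)(C)C)C=CC(=O)C1 | intermediate
11 | methyl 4-chloro-4-oxobutanoate | COC(=O)CCC(=O)Cl | starting material
12 | tert-butyldimethyl(prop-2-yn-1-yloxy)silane | C#CCO[Si](C)(C)C(C)(C)C | starting material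
13 | methyl 7-[(tert-butyldimethylsilyl)oxy]-4-oxohept-5-ynoate | COC(=O)CCC(=O)C#CCO[Si](C)(C)C(C)(C)C | intermediate
14 | methyl (R)-7-[(tert-butyldimethylsilyl)oxy]-4-hydroxyhept-5-ynoate | COC(=O)CC[C@@H](O)C#CCO[Si](C)(C)C(C)(C)C | intermediate
15 | methyl (R)-4-acetoxy-7-[(tert-butyldimethylsilyl)oxy]hept-5-ynoate | COC(=O)CC[C@@H](OC(C)=O)C#CCO[Si](C)(C)C(C)(C)C | intermediate
16 | methyl (R)-4-acetoxy-7-hydroxyhept-5-ynoate | COC(=O)CC[C@@H](OC(C)=O)C#CCO | intermediate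
17 | methyl (4R,5Z)-4-acetoxy-7-hydroxyhept-5-enoate | COC(=O)CC[C@@H](OC(C)=O)/C=C\CO | intermediate
18 | methyl (4R,5Z)-4-acetoxy-7-oxohept-5-enoate | COC(=O)CC[C@@H](OC(C)=O)/C=C\C=O | intermediate
19 | lithium dienolate of 10 (lithium 3-[(2Z,5Z)-octa-2,5-dien-1-yl]-3-[(trimethylsilyl)oxy]cyclopenta-1,4-dien-1-olate, quaternary centre unchanged) | CC/C=C\C/C=C\C[C@]1(O[Si](C)(C)C)C=CC(O[Li])=C1 | intermediate
20 | methyl (4R,5Z)-4-acetoxy-7-hydroxy-7-[(2S)-2-[(2Z,5Z)-octa-2,5-dien-1-yl]-5-oxo-2-[(trimethylsilyl)oxy]cyclopent-3-en-1-yl]hept-5-enoate (epimers at C7 and C8) | CC/C=C\C/C=C\C[C@]1(O[Si](C)(C)C)C=CC(=O)C1C(O)/C=C\[C@@H](CCC(=O)OC)OC(C)=O | intermediate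
21 | C7 methanesulfonate of 20 | CC/C=C\C/C=C\C[C@]1(O[Si](C)(C)C)C=CC(=O)C1C(OS(C)(=O)=O)/C=C\[C@@H](CCC(=O)OC)OC(C)=O | intermediate
22 | methyl (4R,5Z,7E)-4-acetoxy-7-[(2S)-2-[(2Z,5Z)-octa-2,5-dien-1-yl]-5-oxo-2-[(trimethylsilyl)oxy]cyclopent-3-en-1-ylidene]hept-5-enoate | CC/C=C\C/C=C\C[C@]1(O[Si](C)(C)C)C=CC(=O)/C1=C/C=C\[C@@H](CCC(=O)OC)OC(C)=O | intermediate
23 | methyl (4R,5Z,7E)-4-acetoxy-7-[(2S)-2-hydroxy-2-[(2Z,5Z)-octa-2,5-dien-1-yl]-5-oxocyclopent-3-en-1-ylidene]hept-5-enoate | CC/C=C\C/C=C\C[C@]1(O)C=CC(=O)/C1=C/C=C\[C@@H](CCC(=O)OC)OC(C)=O | intermediate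
24 | 17,18-dehydro-clavulone I, methyl (4R,5Z,7E)-4-acetoxy-7-[(2S)-2-acetoxy-2-[(2Z,5Z)-octa-2,5-dien-1-yl]-5-oxocyclopent-3-en-1-ylidene]hept-5-enoate | CC/C=C\C/C=C\C[C@]1(OC(C)=O)C=CC(=O)/C1=C/C=C\[C@@H](CCC(=O)OC)OC(C)=O | target

**Step count**
Total: 16 steps. Longest linear sequence: 10 steps (steps 1–6 then 13–16, or equally steps 7–12 then 13–16).

**Three steps most likely to fail**

Step 3 (semi-hydrogenation of the skipped diyne). Over-reduced or partly reduced material is hard to separate. The fallback builds both Z-alkenes without hydrogenation. It sets out from 1: CH2=CHCH2MgBr (THF, −78 °C) adds 1,2 anti to the silyloxy group and gives (1R,4S)-1-allyl-4-[(tert-butyldimethylsilyl)oxy]cyclopent-2-en-1-ol F1. Me3SiCl/imidazole converts it into (1R,4S)-1-allyl-4-[(tert-butyldimethylsilyl)oxy]-1-[(trimethylsilyl)oxy]cyclopent-2-ene F2. K2OsO4·2H2O (cat.)/NaIO4/2,6-lutidine in dioxane–H2O should cleave only the terminal alkene, since the ring alkene is shielded by two silyloxy-bearing carbons, and gives 2-[(1S,4S)-4-[(tert-butyldimethylsilyl)oxy]-1-[(trimethylsilyl)oxy]cyclopent-2-en-1-yl]acetaldehyde F3. A Z-selective Wittig reaction with (Z)-hex-3-en-1-ylidenetriphenylphosphorane F4 (from bought (Z)-hex-3-en-1-yltriphenylphosphonium bromide and NaN(SiMe3)2, THF, −78 °C) gives (1R,4S)-4-[(tert-butyldimethylsilyl)oxy]-1-[(2Z,5Z)-octa-2,5-dien-1-yl]-1-[(trimethylsilyl)oxy]cyclopent-2-ene F5. n-Bu4NF removes both silyl groups and the route is rejoined at 8.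

Step 13 (aldol with the Z-enal). The enal 18 can isomerize to E before or during the addition, and the lithium aldolate sits close to the C4 acetate. The fallback carries C5–C6 through the aldol as an alkyne. It sets out from 16 and 10: Dess–Martin oxidation of 16 gives methyl (R)-4-acetoxy-7-oxohept-5-ynoate F6, which has no alkene geometry to lose. Its aldol with dienolate 19 (made from 10 as in step 13) gives methyl (4R)-4-acetoxy-7-hydroxy-7-[(2S)-2-[(2Z,5Z)-octa-2,5-dien-1-yl]-5-oxo-2-[(trimethylsilyl)oxy]cyclopent-3-en-1-yl]hept-5-ynoate F7. Semi-hydrogenation of the alkyne (H2, Pd/CaCO3 poisoned with Pb(OAc)2, quinoline, EtOAc) then gives 20, where the route continues.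

Step 14 (mesylation and elimination). The 7E/7Z ratio may be poor, and the silyl ether may be lost. The fallback runs the elimination in the acetate series. It sets out from 20: AcOH–THF–H2O removes the trimethylsilyl group and gives methyl (4R,5Z)-4-acetoxy-7-hydroxy-7-[(2S)-2-hydroxy-2-[(2Z,5Z)-octa-2,5-dien-1-yl]-5-oxocyclopent-3-en-1-yl]hept-5-enoate F8. Ac2O/DMAP/pyridine acetylates both hydroxyls to methyl (4R,5Z)-4,7-diacetoxy-7-[(2S)-2-acetoxy-2-[(2Z,5Z)-octa-2,5-dien-1-yl]-5-oxocyclopent-3-en-1-yl]hept-5-enoate F9, whose β-acetoxy ketone loses acetic acid in the same flask (E1cB). This comes back to the route at 24, bypassing steps 15 and 16.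

**Further compounds**
F1 | step 3 | (1R,4S)-1-allyl-4-[(tert-butyldimethylsilyl)oxy]cyclopent-2-en-1-ol | C=CC[C@]1(O)C=C[C@@H](O[Si](C)(C)C(C)(C)C)C1
F2 | step 3 | (1R,4S)-1-allyl-4-[(tert-butyldimethylsilyl)oxy]-1-[(trimethylsilyl)oxy]cyclopent-2-ene | C=CC[C@]1(O[Si](C)(C)C)C=C[C@@H](O[Si](C)(C)C(C)(C)C)C1
F3 | step 3 | 2-[(1S,4S)-4-[(tert-butyldimethylsilyl)oxy]-1-[(trimethylsilyl)oxy]cyclopent-2-en-1-yl]acetaldehyde | O=CC[C@]1(O[Si](C)(C)C)C=C[C@@H](O[Si](C)(C)C(C)(C)C)C1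
F4 | step 3 | (Z)-hex-3-en-1-ylidenetriphenylphosphorane | CC/C=C\CC=P(c1ccccc1)(c1ccccc1)c1ccccc1
F5 | step 3 | (1R,4S)-4-[(tert-butyldimethylsilyl)oxy]-1-[(2Z,5Z)-octa-2,5-dien-1-yl]-1-[(trimethylsilyl)oxy]cyclopent-2-ene | CC/C=C\C/C=C\C[C@]1(O[Si](C)(C)C)C=C[C@@H](O[Si](C)(C)C(C)(C)C)C1
F6 | step 13 | methyl (R)-4-acetoxy-7-oxohept-5-ynoate | COC(=O)CC[C@@H](OC(C)=O)C#CC=O
F7 | step 13 | methyl (4R)-4-acetoxy-7-hydroxy-7-[(2S)-2-[(2Z,5Z)-octa-2,5-dien-1-yl]-5-oxo-2-[(trimethylsilyl)oxy]cyclopent-3-en-1-yl]hept-5-ynoate | CC/C=C\C/C=C\C[C@]1(O[Si](C)(C)C)C=CC(=O)C1C(O)C#C[C@@H](CCC(=O)OC)OC(C)=O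
F8 | step 14 | methyl (4R,5Z)-4-acetoxy-7-hydroxy-7-[(2S)-2-hydroxy-2-[(2Z,5Z)-octa-2,5-dien-1-yl]-5-oxocyclopent-3-en-1-yl]hept-5-enoate | CC/C=C\C/C=C\C[C@]1(O)C=CC(=O)C1C(O)/C=C\[C@@H](CCC(=O)OC)OC(C)=O
F9 | step 14 | methyl (4R,5Z)-4,7-diacetoxy-7-[(2S)-2-acetoxy-2-[(2Z,5Z)-octa-2,5-dien-1-yl]-5-oxocyclopent-3-en-1-yl]hept-5-enoate | CC/C=C\C/C=C\C[C@]1(OC(C)=O)C=CC(=O)C1C(OC(C)=O)/C=C\[C@@H](CCC(=O)OC)OC(C)=O
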